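**Plan**

1. Retrosynthesis: the first cut is the aryl–C(sp3) bond between C5 of ring A (the 6-hydroxy-dihydrobenzofuran) and C2 of ring B (the 4-hydroxy-6-styryl-dihydrobenzofuran). The ring B half is then cut at O1–C2 (ring contraction of a 4-aryl-dihydrocoumarin), at C3–aryl (conjugate arylation of a coumarin) and at the aryl–vinyl bond of the stilbene. The ring A half is cut at C2–C3 (carbene C–H insertion), at the diaryl ketone and at the benzyl ether.
2. Forward, ring B half: bromocoumarin, Heck reaction (stilbene), Rh-catalysed 1,4-arylation, bromination and ring contraction (closes ring B with a carboxyl group on C2), N-acyloxyphthalimide.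
3. Forward, ring A half: salicylaldehyde, benzyl ether, diaryl ketone, hydrazone, Rh-carbene C–H insertion (closes ring A, cis), acid epimerisation to trans.
4. Union: C2 of ring B is an anomeric-type carbon, bound to the ring oxygen O1 and flanked by the C3 diarylmethine, so a carboxyl group on it is a latent α-oxy radical. Nickel couples that radical with an arylzinc at C5 of ring A; the C5 position (ortho to the C6 oxygen, para to O1) is fixed by a bromine carried from the first ring A intermediate. Global debenzylation follows.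
5. Stereochemistry: C3 of ring B comes from Rh/(R)-Segphos, C3 of ring A from the chiral dirhodium carboxylate, C2 of ring A from thermodynamic control, and C2 of ring B from substrate control in the key step (aryl delivered anti to the C3 aryl group).

Key step: step 17

Assumption: the sense of induction in steps 6 and 15 is assigned by analogy with simpler coumarins and aryl benzyl ethers, and the antipodal ligand is used if either proves reversed; the benzyl-protected aryl building blocks used as starting materials are taken as purchasable.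

**Route**

Step 1
Reactants: 1 4-bromo-2,6-difluorobenzaldehyde
Product: 2 2,6-bis(benzyloxy)-4-bromobenzaldehyde
Conditions: BnOH (2.2 equiv), K2CO3, DMF, 70 °C
Reagents that add atoms: benzyl alcohol OCc1ccccc1
Why: Double SNAr at the two fluorides ortho to the formyl group, which are displaced far faster than the para bromide kept as the handle for the stilbene.

Step 2
Reactants: 2 2,6-bis(benzyloxy)-4-bromobenzaldehyde
Product: 3 2-(benzyloxy)-4-bromo-6-hydroxybenzaldehyde
Conditions: MgBr2·OEt2 (1.2 equiv), toluene/Et2O, 60 °C; 1 M HCl work-up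
Reagents that add atoms: none
Why: Chelation-controlled ether cleavage in which magnesium bridges the formyl oxygen and one ortho benzyloxy oxygen, bromide removes that benzyl group, and the chelated phenoxide formed should protect the second ether.

Step 3
Reactants: 3 2-(benzyloxy)-4-bromo-6-hydroxybenzaldehyde
Product: 5 5-(benzyloxy)-7-bromo-2H-chromen-2-one, via E-cinnamate ester 4 (not isolated)
Conditions: Ph3P=CHCO2Et (1.2 equiv), N,N-diethylaniline, reflux
Reagents that add atoms: ethyl (triphenylphosphoranylidene)acetate CCOC(=O)C=P(c1ccccc1)(c1ccccc1)c1ccccc1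
Why: Wittig olefination gives the E-cinnamate, which at this temperature should isomerise and lactonise onto the free phenol (Wittig-based coumarin synthesis).

Step 4
Reactants: 6 2,4-bis(benzyloxy)benzaldehyde
Product: 7 2,4-bis(benzyloxy)-1-ethenylbenzene
Conditions: Ph3PCH3Br, KOt-Bu, THF, 0 °C to rt
Reagents that add atoms: methyltriphenylphosphonium bromide C[P+](c1ccccc1)(c1ccccc1)c1ccccc1.[Br-]
Why: Wittig methylenation of an aromatic aldehyde.

Step 5
Reactants: 5 5-(benzyloxy)-7-bromo-2H-chromen-2-one; 7 2,4-bis(benzyloxy)-1-ethenylbenzene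
Product: 8 5-(benzyloxy)-7-{(E)-2-[2,4-bis(benzyloxy)phenyl]ethenyl}-2H-chromen-2-one
Conditions: Pd(OAc)2 (5 mol %), P(o-tol)3 (10 mol %), Et3N, DMF, 100 °C
Reagents that add atoms: none
Why: Mizoroki–Heck arylation at the terminal styrene carbon, with syn β-hydride elimination expected to give the E-stilbene.

Step 6
Reactants: 8 5-(benzyloxy)-7-{(E)-2-[2,4-bis(benzyloxy)phenyl]ethenyl}-2H-chromen-2-one; 9 [3,5-bis(benzyloxy)phenyl]boronic acid
Product: 10 (4R)-5-(benzyloxy)-4-[3,5-bis(benzyloxy)phenyl]-7-{(E)-2-[2,4-bis(benzyloxy)phenyl]ethenyl}-3,4-dihydro-2H-chromen-2-one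
Conditions: Rh(acac)(C2H4)2 (3 mol %), (R)-Segphos (3.3 mol %), 9 (3 equiv), dioxane/H2O 10:1, 60 °C; then TsOH (cat.), toluene, to re-close any opened lactone
Reagents that add atoms: none
Why: Hayashi–Miyaura rhodium-catalysed asymmetric 1,4-addition of an arylboronic acid to a coumarin, in which the chiral bisphosphine–arylrhodium species selects the enantioface of C3=C4 and should set C4 as R (the future C3 of ring B).

Step 7
Reactants: 10 (4R)-5-(benzyloxy)-4-[3,5-bis(benzyloxy)phenyl]-7-{(E)-2-[2,4-bis(benzyloxy)phenyl]ethenyl}-3,4-dihydro-2H-chromen-2-one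
Product: 12 (2R,3R)-4-(benzyloxy)-3-[3,5-bis(benzyloxy)phenyl]-6-{(E)-2-[2,4-bis(benzyloxy)phenyl]ethenyl}-2,3-dihydro-1-benzofuran-2-carboxylic acid, via bromolactone 11 (not isolated)
Conditions: LiHMDS, THF, −78 °C; BrCCl2CCl2Br; then 2 M NaOH, MeOH/THF, 0 °C to rt; 1 M HCl
Reagents that add atoms: sodium hydroxide [Na+].[OH-] (carboxyl oxygen); 1,2-dibromotetrachloroethane BrC(Cl)(Cl)C(Cl)(Cl)Br (bromine of 11 only)
Why: Enolate bromination anti to the C4 aryl group followed by a Perkin-type ring contraction, in which hydroxide opens the lactone and the freed phenoxide displaces the α-bromide in a 5-exo-tet SN2 closure of ring B; the benzylic centre is untouched, and the C2 configuration (drawn trans) is of no consequence because step 17 erases it.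

Step 8
Reactants: 12 (2R,3R)-4-(benzyloxy)-3-[3,5-bis(benzyloxy)phenyl]-6-{(E)-2-[2,4-bis(benzyloxy)phenyl]ethenyl}-2,3-dihydro-1-benzofuran-2-carboxylic acid
Product: 13 1,3-dioxoisoindolin-2-yl (2R,3R)-4-(benzyloxy)-3-[3,5-bis(benzyloxy)phenyl]-6-{(E)-2-[2,4-bis(benzyloxy)phenyl]ethenyl}-2,3-dihydro-1-benzofuran-2-carboxylate
Conditions: N-hydroxyphthalimide, DIC, DMAP (cat.), CH2Cl2, rt
Reagents that add atoms: N-hydroxyphthalimide ON1C(=O)c2ccccc2C1=O
Why: Carbodiimide (Steglich-type) esterification to the redox-active N-acyloxyphthalimide.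

Step 9
Reactants: 6 2,4-bis(benzyloxy)benzaldehyde
Product: 14 [2,4-bis(benzyloxy)phenyl]methanol
Conditions: NaBH4, MeOH/THF, 0 °C
Reagents that add atoms: none
Why: Borohydride reduction of the aldehyde.

Step 10
Reactants: 15 5-bromo-2,4-dihydroxybenzaldehyde
Product: 16 4-(benzyloxy)-5-bromo-2-hydroxybenzaldehyde
Conditions: BnBr (1.05 equiv), NaHCO3, MeCN, 70 °C
Reagents that add atoms: benzyl bromide BrCc1ccccc1
Why: Williamson etherification that should be selective for the 4-OH, because the 2-OH is hydrogen-bonded to the formyl group and less acidic.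

Step 11
Reactants: 16 4-(benzyloxy)-5-bromo-2-hydroxybenzaldehyde; 14 [2,4-bis(benzyloxy)phenyl]methanol
Product: 17 4-(benzyloxy)-2-{[2,4-bis(benzyloxy)phenyl]methoxy}-5-bromobenzaldehyde
Conditions: PPh3, DIAD, THF, 0 °C to rt
Reagents that add atoms: none
Why: Mitsunobu etherification of the acidic salicylaldehyde-type phenol with the primary benzylic alcohol.

Step 12
Reactants: 18 1,3-bis(benzyloxy)-5-bromobenzene; 17 4-(benzyloxy)-2-{[2,4-bis(benzyloxy)phenyl]methoxy}-5-bromobenzaldehyde
Product: 20 (4-(benzyloxy)-2-{[2,4-bis(benzyloxy)phenyl]methoxy}-5-bromophenyl)[3,5-bis(benzyloxy)phenyl]methanol (racemic), via aryl Grignard reagent 19 (not isolated)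
Conditions: 18, Mg, THF, 40 °C; then 17, THF, −40 °C to 0 °C; aq. NH4Cl
Reagents that add atoms: none
Why: Grignard addition to the aldehyde, which should be much faster than halogen–magnesium exchange at the aryl bromide of 17; the carbinol centre is removed in step 13.

Step 13
Reactants: 20 (4-(benzyloxy)-2-{[2,4-bis(benzyloxy)phenyl]methoxy}-5-bromophenyl)[3,5-bis(benzyloxy)phenyl]methanol
Product: 21 (4-(benzyloxy)-2-{[2,4-bis(benzyloxy)phenyl]methoxy}-5-bromophenyl)[3,5-bis(benzyloxy)phenyl]methanone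
Conditions: Dess–Martin periodinane, CH2Cl2, rt
Reagents that add atoms: none
Why: Dess–Martin oxidation of the diaryl carbinol to the ketone.

Step 14
Reactants: 21 (4-(benzyloxy)-2-{[2,4-bis(benzyloxy)phenyl]methoxy}-5-bromophenyl)[3,5-bis(benzyloxy)phenyl]methanone
Product: 22 hydrazone of ketone 21 (E/Z mixture)
Conditions: N2H4·H2O, AcOH (cat.), EtOH, 80 °C
Reagents that add atoms: hydrazine NN
Why: Acid-catalysed condensation to the N-unsubstituted hydrazone.

Step 15
Reactants: 22 hydrazone of ketone 21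
Product: 24 (2S,3R)-6-(benzyloxy)-2-[2,4-bis(benzyloxy)phenyl]-3-[3,5-bis(benzyloxy)phenyl]-5-bromo-2,3-dihydro-1-benzofuran (2,3-cis), via diaryldiazomethane 23 (not isolated)
Conditions: MnO2, CH2Cl2, 0 °C; filter; Rh2(R-PTAD)4 (1 mol %), CH2Cl2, 0 °C
Reagents that add atoms: none
Why: MnO2 dehydrogenates the hydrazone to the diazo compound, and the dirhodium donor/donor carbene inserts intramolecularly (1,5) into the benzylic ether C–H, the chiral carboxylate ligands selecting the enantiotopic hydrogen so that C3 should be R while the concerted transition state places the two aryl groups cis.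

Step 16
Reactants: 24 (2S,3R)-6-(benzyloxy)-2-[2,4-bis(benzyloxy)phenyl]-3-[3,5-bis(benzyloxy)phenyl]-5-bromo-2,3-dihydro-1-benzofuran
Product: 25 (2R,3R)-6-(benzyloxy)-2-[2,4-bis(benzyloxy)phenyl]-3-[3,5-bis(benzyloxy)phenyl]-5-bromo-2,3-dihydro-1-benzofuran (2,3-trans)
Conditions: TFA (5 equiv), CH2Cl2, 0 °C
Reagents that add atoms: none
Why: Acid-mediated epimerisation by reversible heterolysis of the O1–C2 bond to a 2,4-dialkoxybenzyl cation that should re-close to the more stable trans ring, C3 keeping its configuration and so dictating 2R.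

Step 17
Reactants: 25 (2R,3R)-6-(benzyloxy)-2-[2,4-bis(benzyloxy)phenyl]-3-[3,5-bis(benzyloxy)phenyl]-5-bromo-2,3-dihydro-1-benzofuran; 13 1,3-dioxoisoindolin-2-yl (2R,3R)-4-(benzyloxy)-3-[3,5-bis(benzyloxy)phenyl]-6-{(E)-2-[2,4-bis(benzyloxy)phenyl]ethenyl}-2,3-dihydro-1-benzofuran-2-carboxylate
Product: 28 deca-O-benzyl derivative of the target, via aryllithium 26 (not isolated), via arylzinc chloride 27 (not isolated)
Conditions: 25 (1.5 equiv), n-BuLi, THF, −78 °C; ZnCl2; then 13, NiCl2·glyme (20 mol %), 4,4′-di-tert-butyl-2,2′-bipyridine (40 mol %), THF/DMF, rt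
Reagents that add atoms: none
Why: The transmetalated arylnickel(I) species reduces the N-acyloxyphthalimide by single-electron transfer, the radical anion fragments with loss of CO2 and phthalimide anion to the C2 radical of ring B (stabilised by the O1 lone pair), and this radical is captured at nickel and released by C(sp3)–C(sp2) reductive elimination from nickel(III) to form the C5(ring A)–C2(ring B) bond. The closest known reaction type is the nickel-catalysed decarboxylative Negishi arylation of secondary α-alkoxy redox-active esters with arylzinc halides, the same logic that gives C-aryl glycosides from anomeric radicals. No ring is closed in this step, since ring B is already in place and only its C2 substituent is exchanged. The new stereocentre C2 of ring B is controlled by the existing C3 centre, whose 3,5-bis(benzyloxy)phenyl group blocks one face of the planar radical and of the alkylnickel species, so the aryl group should be delivered anti to give the 2,3-trans (2R,3R) ring, which is also the thermodynamically preferred isomer. The step needs site selectivity on ring A and diastereoselectivity on ring B: the first is secured because zinc sits only at C5, where the bromine has been carried from compound 15, the second by the C3 aryl group, and C3 itself cannot epimerise because it is never α to a carbonyl or cationic centre during the event.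

Step 18
Reactants: 28 deca-O-benzyl derivative of the target
Product: 29 target
Conditions: BCl3 (30 equiv), pentamethylbenzene (30 equiv), CH2Cl2, −78 °C; MeOH quench
Reagents that add atoms: none
Why: Lewis-acid debenzylation with a non-basic cation scavenger at low temperature, conditions expected to leave the stilbene and both 2-aryl-dihydrobenzofurans intact, with both C2 centres already in their thermodynamically preferred trans arrangement.

**Compound list**

1 | 4-bromo-2,6-difluorobenzaldehyde | O=Cc1c(F)cc(Br)cc1F | starting material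
2 | 2,6-bis(benzyloxy)-4-bromobenzaldehyde | O=Cc1c(OCc9ccccc9)cc(Br)cc1OCc9ccccc9 | intermediate
3 | 2-(benzyloxy)-4-bromo-6-hydroxybenzaldehyde | O=Cc1c(O)cc(Br)cc1OCc9ccccc9 | intermediate
4 | ethyl (E)-3-[2-(benzyloxy)-4-bromo-6-hydroxyphenyl]prop-2-enoate | CCOC(=O)/C=C/c1c(O)cc(Br)cc1OCc9ccccc9 | intermediate
5 | 5-(benzyloxy)-7-bromo-2H-chromen-2-one | O=C1C=Cc2c(OCc9ccccc9)cc(Br)cc2O1 | intermediate
6 | 2,4-bis(benzyloxy)benzaldehyde | O=Cc1ccc(OCc9ccccc9)cc1OCc9ccccc9 | starting material
7 | 2,4-bis(benzyloxy)-1-ethenylbenzene | C=Cc1ccc(OCc9ccccc9)cc1OCc9ccccc9 | intermediate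
8 | 5-(benzyloxy)-7-{(E)-2-[2,4-bis(benzyloxy)phenyl]ethenyl}-2H-chromen-2-one | O=C1C=Cc2c(OCc9ccccc9)cc(/C=C/c3ccc(OCc9ccccc9)cc3OCc9ccccc9)cc2O1 | intermediate
9 | [3,5-bis(benzyloxy)phenyl]boronic acid | OB(O)c1cc(OCc9ccccc9)cc(OCc9ccccc9)c1 | starting material
10 | (4R)-5-(benzyloxy)-4-[3,5-bis(benzyloxy)phenyl]-7-{(E)-2-[2,4-bis(benzyloxy)phenyl]ethenyl}-3,4-dihydro-2H-chromen-2-one | O=C1C[C@H](c3cc(OCc9ccccc9)cc(OCc9ccccc9)c3)c2c(OCc9ccccc9)cc(/C=C/c3ccc(OCc9ccccc9)cc3OCc9ccccc9)cc2O1 | intermediate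
11 | (3S,4R)-3-bromo derivative of 10 (3,4-trans bromolactone) | O=C1[C@@H](Br)[C@H](c3cc(OCc9ccccc9)cc(OCc9ccccc9)c3)c2c(OCc9ccccc9)cc(/C=C/c3ccc(OCc9ccccc9)cc3OCc9ccccc9)cc2O1 | intermediate
12 | (2R,3R)-4-(benzyloxy)-3-[3,5-bis(benzyloxy)phenyl]-6-{(E)-2-[2,4-bis(benzyloxy)phenyl]ethenyl}-2,3-dihydro-1-benzofuran-2-carboxylic acid | OC(=O)[C@@H]1Oc2cc(/C=C/c3ccc(OCc9ccccc9)cc3OCc9ccccc9)cc(OCc9ccccc9)c2[C@H]1c1cc(OCc9ccccc9)cc(OCc9ccccc9)c1 | intermediate
13 | 1,3-dioxoisoindolin-2-yl ester of acid 12 | O=C(ON1C(=O)c2ccccc2C1=O)[C@@H]1Oc2cc(/C=C/c3ccc(OCc9ccccc9)cc3OCc9ccccc9)cc(OCc9ccccc9)c2[C@H]1c1cc(OCc9ccccc9)cc(OCc9ccccc9)c1 | intermediate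
14 | [2,4-bis(benzyloxy)phenyl]methanol | OCc1ccc(OCc9ccccc9)cc1OCc9ccccc9 | intermediate
15 | 5-bromo-2,4-dihydroxybenzaldehyde | O=Cc1cc(Br)c(O)cc1O | starting material
16 | 4-(benzyloxy)-5-bromo-2-hydroxybenzaldehyde | O=Cc1cc(Br)c(OCc9ccccc9)cc1O | intermediate
17 | 4-(benzyloxy)-2-{[2,4-bis(benzyloxy)phenyl]methoxy}-5-bromobenzaldehyde | O=Cc1cc(Br)c(OCc9ccccc9)cc1OCc1ccc(OCc9ccccc9)cc1OCc9ccccc9 | intermediate
18 | 1,3-bis(benzyloxy)-5-bromobenzene | Brc1cc(OCc9ccccc9)cc(OCc9ccccc9)c1 | starting material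
19 | [3,5-bis(benzyloxy)phenyl]magnesium bromide | Br[Mg]c1cc(OCc9ccccc9)cc(OCc9ccccc9)c1 | intermediate
20 | (4-(benzyloxy)-2-{[2,4-bis(benzyloxy)phenyl]methoxy}-5-bromophenyl)[3,5-bis(benzyloxy)phenyl]methanol (racemic) | OC(c1cc(OCc9ccccc9)cc(OCc9ccccc9)c1)c1cc(Br)c(OCc9ccccc9)cc1OCc1ccc(OCc9ccccc9)cc1OCc9ccccc9 | intermediate
21 | (4-(benzyloxy)-2-{[2,4-bis(benzyloxy)phenyl]methoxy}-5-bromophenyl)[3,5-bis(benzyloxy)phenyl]methanone | O=C(c1cc(OCc9ccccc9)cc(OCc9ccccc9)c1)c1cc(Br)c(OCc9ccccc9)cc1OCc1ccc(OCc9ccccc9)cc1OCc9ccccc9 | intermediate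
22 | hydrazone of ketone 21 | NN=C(c1cc(OCc9ccccc9)cc(OCc9ccccc9)c1)c1cc(Br)c(OCc9ccccc9)cc1OCc1ccc(OCc9ccccc9)cc1OCc9ccccc9 | intermediate
23 | diaryldiazomethane from 22 | [N-]=[N+]=C(c1cc(OCc9ccccc9)cc(OCc9ccccc9)c1)c1cc(Br)c(OCc9ccccc9)cc1OCc1ccc(OCc9ccccc9)cc1OCc9ccccc9 | intermediate
24 | (2S,3R)-6-(benzyloxy)-2-[2,4-bis(benzyloxy)phenyl]-3-[3,5-bis(benzyloxy)phenyl]-5-bromo-2,3-dihydro-1-benzofuran (cis) | O(Cc9ccccc9)c1cc(OCc9ccccc9)cc([C@@H]2c3cc(Br)c(OCc9ccccc9)cc3O[C@@H]2c2ccc(OCc9ccccc9)cc2OCc9ccccc9)c1 | intermediate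
25 | (2R,3R)-6-(benzyloxy)-2-[2,4-bis(benzyloxy)phenyl]-3-[3,5-bis(benzyloxy)phenyl]-5-bromo-2,3-dihydro-1-benzofuran (trans) | O(Cc9ccccc9)c1cc(OCc9ccccc9)cc([C@@H]2c3cc(Br)c(OCc9ccccc9)cc3O[C@H]2c2ccc(OCc9ccccc9)cc2OCc9ccccc9)c1 | intermediate
26 | 5-lithio analogue of 25 | O(Cc9ccccc9)c1cc(OCc9ccccc9)cc([C@@H]2c3cc([Li])c(OCc9ccccc9)cc3O[C@H]2c2ccc(OCc9ccccc9)cc2OCc9ccccc9)c1 | intermediate
27 | 5-(chlorozincio) analogue of 25 | O(Cc9ccccc9)c1cc(OCc9ccccc9)cc([C@@H]2c3cc([Zn]Cl)c(OCc9ccccc9)cc3O[C@H]2c2ccc(OCc9ccccc9)cc2OCc9ccccc9)c1 | intermediate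
28 | (2R,3R)-6-(benzyloxy)-5-[(2R,3R)-4-(benzyloxy)-3-[3,5-bis(benzyloxy)phenyl]-6-{(E)-2-[2,4-bis(benzyloxy)phenyl]ethenyl}-2,3-dihydro-1-benzofuran-2-yl]-2-[2,4-bis(benzyloxy)phenyl]-3-[3,5-bis(benzyloxy)phenyl]-2,3-dihydro-1-benzofuran | O(Cc9ccccc9)c1cc(OCc9ccccc9)cc([C@@H]2c3cc([C@@H]4Oc5cc(/C=C/c6ccc(OCc9ccccc9)cc6OCc9ccccc9)cc(OCc9ccccc9)c5[C@H]4c4cc(OCc9ccccc9)cc(OCc9ccccc9)c4)c(OCc9ccccc9)cc3O[C@H]2c2ccc(OCc9ccccc9)cc2OCc9ccccc9)c1 | intermediate
29 | target | Oc1cc(O)cc([C@@H]2c3cc([C@@H]4Oc5cc(/C=C/c6ccc(O)cc6O)cc(O)c5[C@H]4c4cc(O)cc(O)c4)c(O)cc3O[C@H]2c2ccc(O)cc2O)c1 | target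

**Step count and risks**

Total steps: 18. Longest linear sequence: 9 steps (steps 1, 2, 3, 5, 6, 7, 8, 17, 18; the ring A branch, steps 10–18, is equally long).

Steps most likely to fail:

Step 17. The hindered secondary C2 radical may be captured too slowly by the ortho-substituted arylnickel species. It could then be reduced, lose the C3 hydrogen by β-hydride elimination toward an aromatic benzofuran, or suffer a 1,2-aryl shift, while the arylzinc is consumed by homocoupling. The fallback forms the same bond by a polar path. Acid 12 would be decarboxylated oxidatively with lead tetraacetate (pyridine, benzene, rt) to the anomeric acetate F1. F1 would be ionised with TMSOTf at −78 °C in CH2Cl2/toluene in the presence of arylzinc chloride 27 (made from 25 as in step 17). Aryl transfer to the oxocarbenium ion anti to the C3 aryl group returns to the route at 28.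

Step 6. Insertion of the arylrhodium species at C4, next to the peri benzyloxy group, may be outrun by protodeboronation, and enantioface discrimination may erode. The fallback sets the centre by hydride delivery instead of aryl delivery. Coumarin 8 and boronic acid 9 under Pd(II) oxidative Heck conditions (Pd(OAc)2, 1,10-phenanthroline, O2, DMF, 80 °C) would give the 4-arylcoumarin F2. Copper hydride conjugate reduction (Cu(OAc)2, DTBM-Segphos of the appropriate hand, polymethylhydrosiloxane, t-BuOH, toluene) would then return to the route at lactone 10.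

Step 18. Cleavage of ten ethers may stop short, the two benzylic C2–O bonds may ionise and be captured by the scavenger, and the free decaphenol may oxidise in air during isolation, giving mixtures that cannot be purified directly. The fallback sets out from 28 with the same BCl3/pentamethylbenzene treatment and methanol quench. After evaporation the crude phenol would be peracetylated (Ac2O, pyridine, DMAP) to the decaacetate F3, which is purified as a stable neutral compound. The acetates would then be removed with K2CO3 in degassed MeOH at 0 °C to return to the route at 29.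

Further compounds
F1 | step 17 | (3R)-4-(benzyloxy)-3-[3,5-bis(benzyloxy)phenyl]-6-{(E)-2-[2,4-bis(benzyloxy)phenyl]ethenyl}-2,3-dihydro-1-benzofuran-2-yl acetate (anomer mixture) | CC(=O)OC1Oc2cc(/C=C/c3ccc(OCc9ccccc9)cc3OCc9ccccc9)cc(OCc9ccccc9)c2[C@H]1c1cc(OCc9ccccc9)cc(OCc9ccccc9)c1
F2 | step 6 | 5-(benzyloxy)-4-[3,5-bis(benzyloxy)phenyl]-7-{(E)-2-[2,4-bis(benzyloxy)phenyl]ethenyl}-2H-chromen-2-one | O=C1C=C(c3cc(OCc9ccccc9)cc(OCc9ccccc9)c3)c2c(OCc9ccccc9)cc(/C=C/c3ccc(OCc9ccccc9)cc3OCc9ccccc9)cc2O1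
F3 | step 18 | decaacetate of the target | CC(=O)Oc1cc(OC(C)=O)cc([C@@H]2c3cc([C@@H]4Oc5cc(/C=C/c6ccc(OC(C)=O)cc6OC(C)=O)cc(OC(C)=O)c5[C@H]4c4cc(OC(C)=O)cc(OC(C)=O)c4)c(OC(C)=O)cc3O[C@H]2c2ccc(OC(C)=O)cc2OC(C)=O)c1
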